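- In the east run, electrophile plus product stays near the charge, 99.6 % at 1.00 min and 100.6 % at 5.00 min, so we take the part reacted, X, as the electrophile lost on this progress curve.

| flask | electrophile | nucleophile | free base | remark | time |
|---|---|---|---|---|---|
| east | 1 M | 1.3 M | 0.90 M | run made earlier |  |
| Wednesday's | 1.0 M | 1.30 M | 0.800 M |  | 10 min |
| Monday's | 1.0 M | 1.30 M | 1.20 M |  | 10 min |
| Saturday's | 1.0 M | 1.30 M | 1.80 M |  | 10 min |

east run (percent of the electrophile charged)

| time / min | electrophile / % | product / % |
|---|---|---|
| 1.00 | 94.4 | 5.2 |
| 2.00 | 90.4 | 9.8 |
| 3.00 | 86.9 | 13.6 |
| 4.00 | 83.7 | 15.8 |
| 5.00 | 81.8 | 18.8 |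

(readings scatter by 0.3 percentage points)

- no earlier run changes the charge of free base; that part of a forecast is a guess

- part of the electrophile that has reacted at the end, Wednesday's
- part of the electrophile that has reacted at the end, Monday's
- part of the electrophile that has reacted at the end, Saturday's
- what raising the concentration of free base from its lowest to its highest value here does to the part of the electrophile that has reacted (changes below 5 percentage points count as none) (no change / it falls / it rises)

- If X goes as time t to the power n, then log X against log t is a straight line of slope n, so we work on common logarithms of the readings.
- Between 1.00 min and 3.00 min the east run gives n = 0.774; carrying its reading at 5.00 min forward to 10 min with that power gives 31.1 %.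
- The weak link is the constant power: between 3.00 min and 5.00 min the east run gives n = 0.644, which is lower, and that reading carries the scatter of the data.
- We reforge that link by letting n keep falling in a straight line along log t, from the middle of each span to the middle of the span from 5.00 min to 10 min. This gives n = 0.547, the running time exponent: our estimate of the slope of log X against log t from 5.00 min to 10 min.
- Our number is therefore 26.6 % at 10 min; no earlier run varies the free base, so we guess that same value for Wednesday's, Monday's and Saturday's and expect no trend.
- The forecast differs: it gives 25.5 %, 33 % and 42 %, with the answer it rises, on the ground that “A base probably promotes the reaction or mops up the inhibiting acid”.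
- The flasks give 26.3 %, 26.6 % and 26.9 %, so the answer is no change: the change of 0.55 percentage points stands below the margin of 5 points, and the forecast for Saturday's is 15 points too high.

    nucleophile ⇌ dormant form (K = 2.30, k = 0.00180 s⁻¹)
    nucleophile + acid set free ⇌ protonated nucleophile, settled at all times (K = 110 L mol⁻¹)
    acid set free + free base ⇌ salt of the base (K = 170 L mol⁻¹, k = 0.0710 L mol⁻¹ s⁻¹)
    electrophile + nucleophile → acid set free + product (k = 8.00 × 10⁻⁴ L mol⁻¹ s⁻¹)

- With n at 0.547, Monday's reacted part at 5.00 min, 18.5 %, reckons to 27.0 % at 10 min, where Monday's flask gives 26.6 %. The neighbouring flask is Monday's read at 15 min, and the same power carried on from 26.6 % reckons 33.2 %. That neighbouring flask stands at 31.9 % reacted.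

The readings were generated by integration from invented constants; the scatter is artificial.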